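**Assumption:** MOM = methoxymethyl, geranyl = (2E)-3,7-dimethylocta-2,6-dien-1-yl, prenyl = 3-methylbut-2-en-1-yl. Short-lived racemic centres (hemiaminal carbons of 14 and 18, the sp3 ring carbon of 20, the acetal carbon of F2 and F3) are drawn without configuration.

**Retrosynthetic overview**
1. Target 25 ⇐ tetra-MOM ether 24 (acetal cleavage) ⇐ (2S)-flavanone 22 (C3–OH by enolate hydroxylation anti to the C2 aryl group).
2. Ring C is the only ring made (rings A and B are bought as arenes). It closes by an asymmetric intramolecular oxa-Michael addition of the 2′-phenol of chalcone 21 (O1–C2 bond).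
3. 21 ⇐ chalcone 19 by aromatic Claisen shift of a 1,1-dimethylallyl ether, which places the 8-prenyl group and frees only the phenol that must cyclise.
4. 19 ⇐ aryllithium from ring A fragment 10 + Weinreb cinnamamide 16 (ring B fragment): the convergent union.
5. 10 ⇐ phloroglucinol + geraniol + 2-methylbut-3-en-2-ol (geranyl set between two OMOM groups of a symmetric arene); 16 ⇐ 5-methoxyresorcinol.

**Route**

Step 1
Reactants: 1 phloroglucinol
Product: 2 3,5-bis(methoxymethoxy)phenol
Conditions: MOMCl (2.0 equiv), K2CO3 (2.5 equiv), acetone, 0 °C → rt; chromatography (mono- and tris-ethers recycled)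
Reagents that add atoms: chloromethyl methyl ether COCCl
Why: Williamson-type O-alkylation of the symmetric triol with two equivalents of MOMCl gives a statistical mixture from which the bis-ether is separated, leaving exactly one free phenol as the future ring oxygen O1.

Step 2
Reactants: 3 2-methylbut-3-en-2-ol
Product: 5 methyl 2-methylbut-3-en-2-yl carbonate, via lithium alkoxide 4 (not isolated)
Conditions: n-BuLi (1.05 equiv), THF, −78 °C; ClCO2Me, −78 °C → rt
Reagents that add atoms: methyl chloroformate COC(=O)Cl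
Why: O-acylation of the preformed lithium tert-alkoxide by the chloroformate (nucleophilic acyl substitution) gives the tertiary allylic carbonate needed for palladium allylation.

Step 3
Reactants: 2 3,5-bis(methoxymethoxy)phenol; 5 methyl 2-methylbut-3-en-2-yl carbonate
Product: 6 1,3-bis(methoxymethoxy)-5-(2-methylbut-3-en-2-yloxy)benzene
Conditions: Pd(PPh3)4 (3 mol %), THF, 0 °C, 1 h
Reagents that add atoms: none
Why: Tsuji–Trost O-allylation, in which zerovalent palladium ionises the carbonate with loss of CO2 and the phenoxide attacks the more substituted terminus of the 1,1-dimethylallyl palladium complex under kinetic control, gives the tertiary aryl ether, which has no α-hydrogen and tolerates butyllithium.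

Step 4
Reactants: 7 geraniol
Product: 8 geranyl bromide
Conditions: PBr3 (0.4 equiv), Et2O, −10 → 0 °C; used crude
Reagents that add atoms: phosphorus tribromide BrP(Br)Br
Why: SN2 bromination of the primary allylic alcohol through its phosphite ester at low temperature keeps the 2E double bond.

Step 5
Reactants: 6 1,3-bis(methoxymethoxy)-5-(2-methylbut-3-en-2-yloxy)benzene; 8 geranyl bromide
Product: 10 2-geranyl-1,3-bis(methoxymethoxy)-5-(2-methylbut-3-en-2-yloxy)benzene, via aryllithium 9 (not isolated)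
Conditions: n-BuLi (1.1 equiv), THF, 0 °C, 1 h; CuBr·SMe2 (10 mol %), −78 °C; then 8, −78 → 0 °C
Reagents that add atoms: none
Why: Directed ortho-metalation takes place at the carbon flanked by the two chelating OMOM groups (the bulky tertiary ether shields its own ortho positions), and copper-catalysed SN2 allylation with the primary bromide installs the linear geranyl chain with E geometry intact, giving a symmetric arene whose two remaining ring hydrogens are equivalent.

Step 6
Reactants: 11 5-methoxyresorcinol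
Product: 12 1-methoxy-3,5-bis(methoxymethoxy)benzene
Conditions: MOMCl (2.5 equiv), K2CO3 (3 equiv), acetone, 0 °C → rt
Reagents that add atoms: chloromethyl methyl ether COCCl
Why: Williamson-type O-alkylation of both phenols gives a base-stable arene carrying two strong ortho-directing groups.

Step 7
Reactants: 12 1-methoxy-3,5-bis(methoxymethoxy)benzene
Product: 15 4-methoxy-2,6-bis(methoxymethoxy)benzaldehyde, via aryllithium 13 (not isolated), via lithium hemiaminal alkoxide 14 (not isolated)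
Conditions: n-BuLi (1.2 equiv), TMEDA, THF, 0 °C, 1 h; DMF, −78 °C → rt; sat. aq. NH4Cl
Reagents that add atoms: N,N-dimethylformamide CN(C)C=O
Why: Directed ortho-metalation occurs between the two OMOM groups (stronger directors than OMe) and formylation with DMF releases the aldehyde when the hemiaminal alkoxide is hydrolysed.

Step 8
Reactants: 15 4-methoxy-2,6-bis(methoxymethoxy)benzaldehyde
Product: 16 (E)-N-methoxy-3-[4-methoxy-2,6-bis(methoxymethoxy)phenyl]-N-methylprop-2-enamide
Conditions: (EtO)2P(O)CH2C(O)N(OMe)Me (1.2 equiv), NaH (1.2 equiv), THF, 0 °C → rt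
Reagents that add atoms: diethyl [2-[methoxy(methyl)amino]-2-oxoethyl]phosphonate CCOP(=O)(CC(=O)N(C)OC)OCC
Why: Horner–Wadsworth–Emmons olefination with a stabilised phosphonate anion gives the E-configured unsaturated Weinreb amide.

Step 9
Reactants: 10 2-geranyl-1,3-bis(methoxymethoxy)-5-(2-methylbut-3-en-2-yloxy)benzene; 16 (E)-N-methoxy-3-[4-methoxy-2,6-bis(methoxymethoxy)phenyl]-N-methylprop-2-enamide
Product: 19 (E)-1-[3-geranyl-2,4-bis(methoxymethoxy)-6-(2-methylbut-3-en-2-yloxy)phenyl]-3-[4-methoxy-2,6-bis(methoxymethoxy)phenyl]prop-2-en-1-one, via aryllithium 17 (not isolated), via lithium hemiaminal alkoxide 18 (not isolated)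
Conditions: n-BuLi (1.15 equiv), TMEDA, THF, −20 °C, 1.5 h; then 16, −78 → −30 °C; sat. aq. NH4Cl
Reagents that add atoms: none
Why: Directed ortho-metalation of either of the two equivalent ring hydrogens followed by Weinreb ketone synthesis (hard aryllithium adds 1,2 to the hindered cinnamamide and the chelated tetrahedral adduct prevents over-addition) joins the two fragments as the E-chalcone.

Step 10
Reactants: 19 (E)-1-[3-geranyl-2,4-bis(methoxymethoxy)-6-(2-methylbut-3-en-2-yloxy)phenyl]-3-[4-methoxy-2,6-bis(methoxymethoxy)phenyl]prop-2-en-1-one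
Product: 21 (E)-1-[3-geranyl-6-hydroxy-2,4-bis(methoxymethoxy)-5-prenylphenyl]-3-[4-methoxy-2,6-bis(methoxymethoxy)phenyl]prop-2-en-1-one, via Claisen dienone 20 (not isolated)
Conditions: toluene (degassed), BHT (cat.), 105 °C, 3 h
Reagents that add atoms: none
Why: Aromatic Claisen rearrangement ([3,3]-sigmatropic shift) of the 1,1-dimethylallyl ether to the only free ortho carbon turns the allyl unit into a normal prenyl group and, after tautomerisation of the dienone, frees the one phenol that becomes O1, so the 6-geranyl/8-prenyl pattern is fixed without ambiguity.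

Step 11
Reactants: 21 (E)-1-[3-geranyl-6-hydroxy-2,4-bis(methoxymethoxy)-5-prenylphenyl]-3-[4-methoxy-2,6-bis(methoxymethoxy)phenyl]prop-2-en-1-one
Product: 22 (2S)-6-geranyl-5,7-bis(methoxymethoxy)-2-[4-methoxy-2,6-bis(methoxymethoxy)phenyl]-8-prenylchroman-4-one
Conditions: N-[3,5-bis(trifluoromethyl)phenyl]-N′-[(9R)-6′-methoxycinchonan-9-yl]thiourea (20 mol %), toluene, 0 °C → rt, 48 h
Reagents that add atoms: none
Why: Intramolecular oxa-Michael addition (6-endo-trig) under bifunctional organocatalysis, in which the quinuclidine nitrogen activates the phenol while the thiourea binds the enone carbonyl, delivers the phenol oxygen to one enantiotopic face of the β-carbon and sets C2 as S (the same spatial arrangement is named R once C3 carries OH).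

Step 12
Reactants: 22 (2S)-6-geranyl-5,7-bis(methoxymethoxy)-2-[4-methoxy-2,6-bis(methoxymethoxy)phenyl]-8-prenylchroman-4-one
Product: 24 (2R,3R)-6-geranyl-3-hydroxy-5,7-bis(methoxymethoxy)-2-[4-methoxy-2,6-bis(methoxymethoxy)phenyl]-8-prenylchroman-4-one, via sodium enolate 23 (not isolated)
Conditions: NaN(SiMe3)2 (1.1 equiv), THF, −78 °C, 20 min; 2-(phenylsulfonyl)-3-phenyloxaziridine (1.3 equiv), −78 °C; sat. aq. NH4Cl at −78 °C
Reagents that add atoms: 2-(phenylsulfonyl)-3-phenyloxaziridine O=S(=O)(c1ccccc1)N1OC1c1ccccc1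
Why: Davis oxidation of the enolate formed at −78 °C (cold enough to suppress retro-oxa-Michael ring opening, and the oxaziridine leaves the side-chain alkenes alone) transfers oxygen to C3 on the face anti to the pseudo-equatorial C2 aryl group, giving the 2,3-trans (2R,3R) alcohol, which is also the thermodynamic isomer.

Step 13
Reactants: 24 (2R,3R)-6-geranyl-3-hydroxy-5,7-bis(methoxymethoxy)-2-[4-methoxy-2,6-bis(methoxymethoxy)phenyl]-8-prenylchroman-4-one
Product: 25 (2R,3R)-2-(2,6-dihydroxy-4-methoxyphenyl)-6-geranyl-3,5,7-trihydroxy-8-prenylchroman-4-one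
Conditions: HCl (ca. 0.3 M, cat.), MeOH/THF 3:1, 35 °C, argon, monitored to completion
Reagents that add atoms: none
Why: Acid-catalysed transacetalisation to methanol removes all four MOM groups under conditions mild enough to spare the prenyl and geranyl alkenes, C3 is untouched and the 2,3-trans arrangement is the thermodynamically preferred one, so the (2R,3R) configuration is kept.

**Compound list**

1 | phloroglucinol (benzene-1,3,5-triol) | Oc1cc(O)cc(O)c1 | starting material
2 | 3,5-bis(methoxymethoxy)phenol | COCOc1cc(O)cc(OCOC)c1 | intermediate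
3 | 2-methylbut-3-en-2-ol | CC(C)(O)C=C | starting material
4 | lithium 2-methylbut-3-en-2-olate | [Li]OC(C)(C)C=C | intermediate
5 | methyl 2-methylbut-3-en-2-yl carbonate | COC(=O)OC(C)(C)C=C | intermediate
6 | 1,3-bis(methoxymethoxy)-5-(2-methylbut-3-en-2-yloxy)benzene | C=CC(C)(C)Oc1cc(OCOC)cc(OCOC)c1 | intermediate
7 | geraniol, (2E)-3,7-dimethylocta-2,6-dien-1-ol | CC(C)=CCC/C(C)=C/CO | starting material
8 | geranyl bromide, (2E)-1-bromo-3,7-dimethylocta-2,6-diene | CC(C)=CCC/C(C)=C/CBr | intermediate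
9 | [2,6-bis(methoxymethoxy)-4-(2-methylbut-3-en-2-yloxy)phenyl]lithium | [Li]c1c(OCOC)cc(OC(C)(C)C=C)cc1OCOC | intermediate
10 | 2-geranyl-1,3-bis(methoxymethoxy)-5-(2-methylbut-3-en-2-yloxy)benzene | C=CC(C)(C)Oc1cc(OCOC)c(C/C=C(\C)CCC=C(C)C)c(OCOC)c1 | intermediate
11 | 5-methoxyresorcinol (5-methoxybenzene-1,3-diol) | COc1cc(O)cc(O)c1 | starting material
12 | 1-methoxy-3,5-bis(methoxymethoxy)benzene | COCOc1cc(OC)cc(OCOC)c1 | intermediate
13 | [4-methoxy-2,6-bis(methoxymethoxy)phenyl]lithium | [Li]c1c(OCOC)cc(OC)cc1OCOC | intermediate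
14 | lithium (dimethylamino)[4-methoxy-2,6-bis(methoxymethoxy)phenyl]methanolate (racemic) | CN(C)C(O[Li])c1c(OCOC)cc(OC)cc1OCOC | intermediate
15 | 4-methoxy-2,6-bis(methoxymethoxy)benzaldehyde | O=Cc1c(OCOC)cc(OC)cc1OCOC | intermediate
16 | (E)-N-methoxy-3-[4-methoxy-2,6-bis(methoxymethoxy)phenyl]-N-methylprop-2-enamide | CON(C)C(=O)/C=C/c1c(OCOC)cc(OC)cc1OCOC | intermediate
17 | [3-geranyl-2,4-bis(methoxymethoxy)-6-(2-methylbut-3-en-2-yloxy)phenyl]lithium | [Li]c1c(OC(C)(C)C=C)cc(OCOC)c(C/C=C(\C)CCC=C(C)C)c1OCOC | intermediate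
18 | lithium (E)-1-[3-geranyl-2,4-bis(methoxymethoxy)-6-(2-methylbut-3-en-2-yloxy)phenyl]-1-[methoxy(methyl)amino]-3-[4-methoxy-2,6-bis(methoxymethoxy)phenyl]prop-2-en-1-olate (racemic) | C=CC(C)(C)Oc1cc(OCOC)c(C/C=C(\C)CCC=C(C)C)c(OCOC)c1C(O[Li])(N(C)OC)/C=C/c1c(OCOC)cc(OC)cc1OCOC | intermediate
19 | (E)-1-[3-geranyl-2,4-bis(methoxymethoxy)-6-(2-methylbut-3-en-2-yloxy)phenyl]-3-[4-methoxy-2,6-bis(methoxymethoxy)phenyl]prop-2-en-1-one | C=CC(C)(C)Oc1cc(OCOC)c(C/C=C(\C)CCC=C(C)C)c(OCOC)c1C(=O)/C=C/c1c(OCOC)cc(OC)cc1OCOC | intermediate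
20 | 4-geranyl-3,5-bis(methoxymethoxy)-6-[(E)-3-[4-methoxy-2,6-bis(methoxymethoxy)phenyl]prop-2-enoyl]-2-prenylcyclohexa-3,5-dien-1-one (racemic) | O=C1C(CC=C(C)C)C(OCOC)=C(C/C=C(\C)CCC=C(C)C)C(OCOC)=C1C(=O)/C=C/c1c(OCOC)cc(OC)cc1OCOC | intermediate
21 | (E)-1-[3-geranyl-6-hydroxy-2,4-bis(methoxymethoxy)-5-prenylphenyl]-3-[4-methoxy-2,6-bis(methoxymethoxy)phenyl]prop-2-en-1-one | CC(C)=CCc1c(O)c(C(=O)/C=C/c2c(OCOC)cc(OC)cc2OCOC)c(OCOC)c(C/C=C(\C)CCC=C(C)C)c1OCOC | intermediate
22 | (2S)-6-geranyl-5,7-bis(methoxymethoxy)-2-[4-methoxy-2,6-bis(methoxymethoxy)phenyl]-8-prenylchroman-4-one | COc1cc(OCOC)c([C@H]2Oc3c(CC=C(C)C)c(OCOC)c(C/C=C(\C)CCC=C(C)C)c(OCOC)c3C(=O)C2)c(OCOC)c1 | intermediate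
23 | sodium enolate of 22 (C4–ONa, C3=C4; C2 configuration unchanged) | COc1cc(OCOC)c([C@H]2Oc3c(CC=C(C)C)c(OCOC)c(C/C=C(\C)CCC=C(C)C)c(OCOC)c3C(O[Na])=C2)c(OCOC)c1 | intermediate
24 | (2R,3R)-6-geranyl-3-hydroxy-5,7-bis(methoxymethoxy)-2-[4-methoxy-2,6-bis(methoxymethoxy)phenyl]-8-prenylchroman-4-one | COc1cc(OCOC)c([C@H]2Oc3c(CC=C(C)C)c(OCOC)c(C/C=C(\C)CCC=C(C)C)c(OCOC)c3C(=O)[C@@H]2O)c(OCOC)c1 | intermediate
25 | (2R,3R)-2-(2,6-dihydroxy-4-methoxyphenyl)-6-geranyl-3,5,7-trihydroxy-8-prenylchroman-4-one (CNP0304077.2) | COc1cc(O)c([C@H]2Oc3c(CC=C(C)C)c(O)c(C/C=C(\C)CCC=C(C)C)c(O)c3C(=O)[C@@H]2O)c(O)c1 | target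

**Step count**

- Total: 13 steps.
- Longest linear sequence: 8 steps (1, 3, 5, 9, 10, 11, 12, 13; the ring B branch 6, 7, 8, 9–13 is equally long).

**Steps most likely to fail, with fallbacks**

Step 11 (asymmetric oxa-Michael closure). The β-carbon is electron-rich and flanked by two ortho OMOM groups, so rate and enantiomeric excess may be low and the addition is reversible. The sense of induction is an expectation, not an established result for this substrate, and must be confirmed on 22 (circular dichroism); the (8α,9S) quinine-derived pseudo-enantiomer of the catalyst gives the antipode. Fallback, setting out from 21: NaOAc in refluxing EtOH closes ring C by the same oxa-Michael addition without stereocontrol and gives racemic 6-geranyl-5,7-bis(methoxymethoxy)-2-[4-methoxy-2,6-bis(methoxymethoxy)phenyl]-8-prenylchroman-4-one F4. Kinetic resolution by Noyori–Ikariya transfer hydrogenation with RhCl(C5Me5)[(R,R)-TsNCH(Ph)CH(Ph)NH2] (1 mol %), HCO2H/Et3N, EtOAc, rt, reduces only the (2R)-ketone, to (2R,4R)-6-geranyl-5,7-bis(methoxymethoxy)-2-[4-methoxy-2,6-bis(methoxymethoxy)phenyl]-8-prenylchroman-4-ol F5. The unreacted (2S)-ketone is separated by chromatography, and the route is rejoined at 22.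

Step 9 (lithiation next to the allyl ether and acylation). The aryllithium sits ortho to the 1,1-dimethylallyl ether and may add to its vinyl group before it is acylated. Fallback, setting out from 10: heating 10 in toluene at 105 °C performs the Claisen shift first and gives 4-geranyl-3,5-bis(methoxymethoxy)-2-prenylphenol F1. Ethyl vinyl ether with catalytic pyridinium p-toluenesulfonate in CH2Cl2 converts it into 1-(1-ethoxyethoxy)-4-geranyl-3,5-bis(methoxymethoxy)-2-prenylbenzene F2. The single ring hydrogen left is lithiated (n-BuLi, TMEDA, THF, −20 °C) and acylated with 16 to give (E)-1-[6-(1-ethoxyethoxy)-3-geranyl-2,4-bis(methoxymethoxy)-5-prenylphenyl]-3-[4-methoxy-2,6-bis(methoxymethoxy)phenyl]prop-2-en-1-one F3. Pyridinium p-toluenesulfonate in EtOH at rt removes the ethoxyethyl acetal far faster than the MOM acetals, and the route is rejoined at 21.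

Step 12 (enolate hydroxylation). The flavanone enolate can open to the chalcone phenoxide, which would erode C2 and lower the yield. Fallback, setting out from 19, with the C3 oxygen put in before ring closure: Juliá–Colonna epoxidation (poly-L-leucine, urea–hydrogen peroxide, DBU, THF, rt) attacks only the electron-poor enone and gives [3-geranyl-2,4-bis(methoxymethoxy)-6-(2-methylbut-3-en-2-yloxy)phenyl][(2R,3S)-3-[4-methoxy-2,6-bis(methoxymethoxy)phenyl]oxiran-2-yl]methanone F6. The Claisen shift (toluene, 105 °C) then unveils the phenol in [3-geranyl-6-hydroxy-2,4-bis(methoxymethoxy)-5-prenylphenyl][(2R,3S)-3-[4-methoxy-2,6-bis(methoxymethoxy)phenyl]oxiran-2-yl]methanone F7. Catalytic pyridinium p-toluenesulfonate in CH2Cl2 closes ring C by 6-endo opening of the epoxide at the benzylic carbon. C3 keeps the R configuration of the retained epoxide C–O bond and C2 ends trans (inversion, and also the thermodynamic outcome). The route is rejoined at 24.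

**Further compounds**

F1 | step 9 | 4-geranyl-3,5-bis(methoxymethoxy)-2-prenylphenol | Oc1cc(OCOC)c(C/C=C(\C)CCC=C(C)C)c(OCOC)c1CC=C(C)C
F2 | step 9 | 1-(1-ethoxyethoxy)-4-geranyl-3,5-bis(methoxymethoxy)-2-prenylbenzene (racemic acetal) | CCOC(C)Oc1cc(OCOC)c(C/C=C(\C)CCC=C(C)C)c(OCOC)c1CC=C(C)C
F3 | step 9 | (E)-1-[6-(1-ethoxyethoxy)-3-geranyl-2,4-bis(methoxymethoxy)-5-prenylphenyl]-3-[4-methoxy-2,6-bis(methoxymethoxy)phenyl]prop-2-en-1-one (racemic acetal) | CCOC(C)Oc1c(CC=C(C)C)c(OCOC)c(C/C=C(\C)CCC=C(C)C)c(OCOC)c1C(=O)/C=C/c1c(OCOC)cc(OC)cc1OCOC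
F4 | step 11 | racemic 6-geranyl-5,7-bis(methoxymethoxy)-2-[4-methoxy-2,6-bis(methoxymethoxy)phenyl]-8-prenylchroman-4-one | COc1cc(OCOC)c(C2Oc3c(CC=C(C)C)c(OCOC)c(C/C=C(\C)CCC=C(C)C)c(OCOC)c3C(=O)C2)c(OCOC)c1
F5 | step 11 | (2R,4R)-6-geranyl-5,7-bis(methoxymethoxy)-2-[4-methoxy-2,6-bis(methoxymethoxy)phenyl]-8-prenylchroman-4-ol | COc1cc(OCOC)c([C@@H]2Oc3c(CC=C(C)C)c(OCOC)c(C/C=C(\C)CCC=C(C)C)c(OCOC)c3[C@H](O)C2)c(OCOC)c1
F6 | step 12 | [3-geranyl-2,4-bis(methoxymethoxy)-6-(2-methylbut-3-en-2-yloxy)phenyl][(2R,3S)-3-[4-methoxy-2,6-bis(methoxymethoxy)phenyl]oxiran-2-yl]methanone | C=CC(C)(C)Oc1cc(OCOC)c(C/C=C(\C)CCC=C(C)C)c(OCOC)c1C(=O)[C@@H]2O[C@H]2c2c(OCOC)cc(OC)cc2OCOC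
F7 | step 12 | [3-geranyl-6-hydroxy-2,4-bis(methoxymethoxy)-5-prenylphenyl][(2R,3S)-3-[4-methoxy-2,6-bis(methoxymethoxy)phenyl]oxiran-2-yl]methanone | CC(C)=CCc1c(O)c(C(=O)[C@@H]2O[C@H]2c2c(OCOC)cc(OC)cc2OCOC)c(OCOC)c(C/C=C(\C)CCC=C(C)C)c1OCOC
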